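**Plan**
- Retrosynthetic cuts, in order: the four Si–O bonds; C2–C3 of ring C (carbenoid C–H insertion); the diazo group (taken back to an acetyl group); O1–CH2 (Mitsunobu ether); C8–CH2 of the side chain (B-alkyl Suzuki). This leaves phloroacetophenone, a chromen-6-ylmethanol and a C5 alkene.
- Enabling feature: C2–H is alpha to O1 and benzylic to the oxygen-rich ring B, and C2 lies six atoms from C3 along C3–C4–C4a–C8a–O1–C2. A carbenoid at C3 on an acyl group at C4a can therefore reach it by 1,6-insertion.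
- Forward order: the pyran of ring B is built first (chromanone from 4-bromoresorcinol, then chromene and a CH2OH handle). Ring A receives the side chain at the future C8, the two halves are joined through O1, and ring C closes last.
- Stereochemistry: C2 is the only stereocentre. It is set in the ring-C closure by a chiral dirhodium tetracarboxylate that selects one enantiotopic benzylic hydrogen, and buffered desilylation keeps it.

Key step: step 12

Assumption: in step 12 whichever enantiomer of Rh2(PTTL)4 delivers the 2S product is used. Flavanone numbering (O1, C2, C3, C4, C4a, C5–C8, C8a) is used for ring atoms; TIPS = triisopropylsilyl, TES = triethylsilyl.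

**Step 1**
Reactants: 1 4-bromobenzene-1,3-diol; 2 3-methylbut-2-enoic acid
Product: 4 6-bromo-7-hydroxy-2,2-dimethylchroman-4-one, via aryl enone 3 (not isolated)
Conditions: P2O5/MsOH (1:10 w/w), 70 °C
Reagents that add atoms: none
Why: Friedel–Crafts acylation at the ring position para to one hydroxyl and ortho to the other (bromine blocks the alternative) is followed by intramolecular oxa-Michael addition of the ortho hydroxyl, the standard chromanone synthesis from resorcinols.

**Step 2**
Reactants: 4 6-bromo-7-hydroxy-2,2-dimethylchroman-4-one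
Product: 5 6-bromo-2,2-dimethyl-7-(TIPSO)chroman-4-one
Conditions: TIPSCl, imidazole, DMF, rt
Reagents that add atoms: triisopropylsilyl chloride, CC(C)[Si](Cl)(C(C)C)C(C)C
Why: Routine phenol silylation; the bulky TIPS ether should tolerate borohydride, catalytic acid, organolithium and aqueous phosphate, and resists anionic oxygen-to-carbon silyl migration in step 4.

**Step 3**
Reactants: 5 6-bromo-2,2-dimethyl-7-(TIPSO)chroman-4-one
Product: 7 6-bromo-2,2-dimethyl-7-(TIPSO)-2H-chromene, via chromanol 6 (not isolated)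
Conditions: NaBH4, THF/EtOH, 0 °C to rt; aqueous work-up; then pTsOH·H2O (cat.), toluene, 80 °C
Reagents that add atoms: none
Why: Borohydride reduction of the aryl ketone and acid-catalysed E1 dehydration of the benzylic alcohol, assisted by the para silyloxy group, is the usual chromanone-to-2H-chromene conversion.

**Step 4**
Reactants: 7 6-bromo-2,2-dimethyl-7-(TIPSO)-2H-chromene
Product: 9 2,2-dimethyl-7-(TIPSO)-2H-chromene-6-carbaldehyde, via aryllithium 8 (not isolated)
Conditions: n-BuLi, THF, −78 °C; then DMF, −78 to 0 °C; aq NH4Cl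
Reagents that add atoms: N,N-dimethylformamide, CN(C)C=O
Why: Bromine–lithium exchange and Bouveault formylation; at −78 °C the aryllithium should be trapped before the bulky silyl group can migrate from oxygen to carbon.

**Step 5**
Reactants: 9 2,2-dimethyl-7-(TIPSO)-2H-chromene-6-carbaldehyde
Product: 10 [2,2-dimethyl-7-(TIPSO)-2H-chromen-6-yl]methanol
Conditions: NaBH4, THF/EtOH, 0 °C
Reagents that add atoms: none
Why: Chemoselective borohydride reduction of the aldehyde leaves the chromene double bond and the aryl silyl ether untouched, and the TIPS group should not shift to the new alkoxide at 0 °C.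

**Step 6**
Reactants: 11 2-methylbut-3-en-2-ol
Product: 12 triethyl[(2-methylbut-3-en-2-yl)oxy]silane
Conditions: TESCl, imidazole, DMAP (cat.), DMF, rt
Reagents that add atoms: triethylsilyl chloride, CC[Si](Cl)(CC)CC
Why: Silylation caps the only aliphatic hydroxyl so that it can neither quench the enolate of step 11 nor undergo O–H insertion in step 12.

**Step 7**
Reactants: 13 2',4',6'-trihydroxyacetophenone
Product: 14 1-[2-hydroxy-4,6-bis(TIPSO)phenyl]ethanone
Conditions: TIPSCl (2.2 equiv), imidazole, DMAP (cat.), DMF, 0 °C to rt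
Reagents that add atoms: triisopropylsilyl chloride, CC(C)[Si](Cl)(C(C)C)C(C)C
Why: The 4-hydroxyl and one ortho hydroxyl are silylated while the last ortho hydroxyl stays hydrogen-bonded to the acetyl carbonyl and is far less nucleophilic, the usual outcome of bis-protection of phloroacetophenone.

**Step 8**
Reactants: 14 1-[2-hydroxy-4,6-bis(TIPSO)phenyl]ethanone
Product: 15 1-[2-hydroxy-3-iodo-4,6-bis(TIPSO)phenyl]ethanone
Conditions: NIS (1.05 equiv), CH2Cl2, 0 °C to rt, dark
Reagents that add atoms: N-iodosuccinimide, O=C1CCC(=O)N1I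
Why: Electrophilic aromatic iodination should go ortho to the free phenol at C3, because the only other open position is wedged between two TIPS ethers.

**Step 9**
Reactants: 15 1-[2-hydroxy-3-iodo-4,6-bis(TIPSO)phenyl]ethanone; 12 triethyl[(2-methylbut-3-en-2-yl)oxy]silane
Product: 17 1-[2-hydroxy-3-(3-methyl-3-TESO-butyl)-4,6-bis(TIPSO)phenyl]ethanone, via alkylborane 16 (not isolated)
Conditions: 12, 9-BBN, THF, rt; then aq K3PO4, 15, Pd(OAc)2 (5 mol %), SPhos (10 mol %), THF, 60 °C
Reagents that add atoms: none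
Why: Anti-Markovnikov hydroboration of the terminal alkene is followed by B-alkyl Suzuki–Miyaura coupling, with the biarylphosphine supporting oxidative addition into the hindered, electron-rich aryl iodide; the borane is fully consumed before the ketone is introduced.

**Step 10**
Reactants: 17 1-[2-hydroxy-3-(3-methyl-3-TESO-butyl)-4,6-bis(TIPSO)phenyl]ethanone; 10 [2,2-dimethyl-7-(TIPSO)-2H-chromen-6-yl]methanol
Product: 18 1-[2-{[2,2-dimethyl-7-(TIPSO)-2H-chromen-6-yl]methoxy}-3-(3-methyl-3-TESO-butyl)-4,6-bis(TIPSO)phenyl]ethanone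
Conditions: PPh3, DIAD, toluene, 0 °C to rt
Reagents that add atoms: none
Why: Mitsunobu etherification, in which the ortho-acyl phenol is acidic enough to protonate the betaine and displaces the primary benzylic oxyphosphonium by SN2 under neutral conditions that spare every silyl ether.

**Step 11**
Reactants: 18 1-[2-{[2,2-dimethyl-7-(TIPSO)-2H-chromen-6-yl]methoxy}-3-(3-methyl-3-TESO-butyl)-4,6-bis(TIPSO)phenyl]ethanone
Product: 20 2-diazo-1-[2-{[2,2-dimethyl-7-(TIPSO)-2H-chromen-6-yl]methoxy}-3-(3-methyl-3-TESO-butyl)-4,6-bis(TIPSO)phenyl]ethanone, via trifluoroacetyl diketone 19 (not isolated)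
Conditions: LiN(SiMe3)2, THF, −78 °C; CF3CO2CH2CF3; aq NH4Cl; then MsN3, Et3N, H2O (1 equiv), MeCN, rt
Reagents that add atoms: methanesulfonyl azide, CS(=O)(=O)N=[N+]=[N-]
Why: Danheiser deacylative diazo transfer, in which the lithium enolate of the methyl ketone is trifluoroacetylated and the activated 1,3-diketone takes up the diazo group with loss of the trifluoroacetyl group as the N-acylsulfonamide.

**Step 12**
Reactants: 20 2-diazo-1-[2-{[2,2-dimethyl-7-(TIPSO)-2H-chromen-6-yl]methoxy}-3-(3-methyl-3-TESO-butyl)-4,6-bis(TIPSO)phenyl]ethanone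
Product: 21 (2S)-2-[2,2-dimethyl-7-(TIPSO)-2H-chromen-6-yl]-8-(3-methyl-3-TESO-butyl)-5,7-bis(TIPSO)chroman-4-one
Conditions: Rh2(PTTL)4 [dirhodium tetrakis(N-phthaloyl-tert-leucinate)] (2 mol %; ligand enantiomer chosen to give 21), CH2Cl2, 0 °C, slow addition of 20
Reagents that add atoms: none
Why: The dirhodium carboxylate expels N2 from 20 and the electrophilic rhodium carbenoid at C3 attacks one of the two enantiotopic C–H bonds of the O1–CH2–aryl group through a concerted, asynchronous three-centre transition state with hydride-transfer character, forming C2–C3. The closest known reaction type is the dirhodium-carboxylate-catalysed intramolecular C–H insertion of 2-alkoxyaryl diazoketones to chroman-4-ones, including its enantioselective form with chiral carboxylates. Ring C closes by 1,6 C–H insertion through a six-membered array of C3, C4, C4a, C8a, O1 and the benzylic carbon. C2 is the only new stereocentre and is set by the catalyst, whose phthalimido walls decide which enantiotopic hydrogen the carbenoid reaches. The step needs insertion to outrun oxonium ylide formation at O1 with [1,2]-benzyl shift to a benzofuranone. The substrate helps because the target C–H is doubly activated (alpha to O1, benzylic to a ring with ortho and para oxygen donors), O1 is a weakly basic aryl ether oxygen crowded by the C8 chain, no C–H sits at the 1,5 position, and every hydroxyl is silylated so O–H insertion is excluded.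

**Step 13**
Reactants: 21 (2S)-2-[2,2-dimethyl-7-(TIPSO)-2H-chromen-6-yl]-8-(3-methyl-3-TESO-butyl)-5,7-bis(TIPSO)chroman-4-one
Product: 22 (2S)-5,7-dihydroxy-2-(7-hydroxy-2,2-dimethyl-2H-chromen-6-yl)-8-(3-hydroxy-3-methylbutyl)chroman-4-one
Conditions: TBAF, AcOH (1:1, excess), THF, 0 °C to rt
Reagents that add atoms: none
Why: Fluoride cleaves all four Si–O bonds, while the acetic acid buffer keeps the phenols protonated so ring C cannot open by retro-oxa-Michael reaction (the racemisation path of 2'-hydroxyflavanones) and is too weak to cyclise the tertiary alcohol onto the 7-hydroxyl.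

**Compound list**
1 | 4-bromobenzene-1,3-diol | Oc1ccc(Br)c(O)c1 | starting material
2 | 3-methylbut-2-enoic acid | CC(C)=CC(=O)O | starting material
3 | 1-(5-bromo-2,4-dihydroxyphenyl)-3-methylbut-2-en-1-one | CC(C)=CC(=O)c1cc(Br)c(O)cc1O | intermediate
4 | 6-bromo-7-hydroxy-2,2-dimethylchroman-4-one | CC1(C)CC(=O)c2cc(Br)c(O)cc2O1 | intermediate
5 | 6-bromo-2,2-dimethyl-7-(triisopropylsilyloxy)chroman-4-one | CC1(C)CC(=O)c2cc(Br)c(O[Si](C(C)C)(C(C)C)C(C)C)cc2O1 | intermediate
6 | 6-bromo-2,2-dimethyl-7-(triisopropylsilyloxy)chroman-4-ol (racemic) | CC1(C)CC(O)c2cc(Br)c(O[Si](C(C)C)(C(C)C)C(C)C)cc2O1 | intermediate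
7 | 6-bromo-2,2-dimethyl-7-(triisopropylsilyloxy)-2H-chromene | CC1(C)C=Cc2cc(Br)c(O[Si](C(C)C)(C(C)C)C(C)C)cc2O1 | intermediate
8 | [2,2-dimethyl-7-(triisopropylsilyloxy)-2H-chromen-6-yl]lithium | [Li]c1cc2C=CC(C)(C)Oc2cc1O[Si](C(C)C)(C(C)C)C(C)C | intermediate
9 | 2,2-dimethyl-7-(triisopropylsilyloxy)-2H-chromene-6-carbaldehyde | CC1(C)C=Cc2cc(C=O)c(O[Si](C(C)C)(C(C)C)C(C)C)cc2O1 | intermediate
10 | [2,2-dimethyl-7-(triisopropylsilyloxy)-2H-chromen-6-yl]methanol | CC1(C)C=Cc2cc(CO)c(O[Si](C(C)C)(C(C)C)C(C)C)cc2O1 | intermediate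
11 | 2-methylbut-3-en-2-ol | CC(C)(O)C=C | starting material
12 | triethyl[(2-methylbut-3-en-2-yl)oxy]silane | CC(C)(O[Si](CC)(CC)CC)C=C | intermediate
13 | 2',4',6'-trihydroxyacetophenone | CC(=O)c1c(O)cc(O)cc1O | starting material
14 | 1-[2-hydroxy-4,6-bis(triisopropylsilyloxy)phenyl]ethanone | CC(=O)c1c(O)cc(O[Si](C(C)C)(C(C)C)C(C)C)cc1O[Si](C(C)C)(C(C)C)C(C)C | intermediate
15 | 1-[2-hydroxy-3-iodo-4,6-bis(triisopropylsilyloxy)phenyl]ethanone | CC(=O)c1c(O)c(I)c(O[Si](C(C)C)(C(C)C)C(C)C)cc1O[Si](C(C)C)(C(C)C)C(C)C | intermediate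
16 | 9-[3-methyl-3-(triethylsilyloxy)butyl]-9-borabicyclo[3.3.1]nonane | CC(C)(O[Si](CC)(CC)CC)CCB1C2CCCC1CCC2 | intermediate
17 | 1-[2-hydroxy-3-(3-methyl-3-triethylsilyloxybutyl)-4,6-bis(triisopropylsilyloxy)phenyl]ethanone | CC(=O)c1c(O)c(CCC(C)(C)O[Si](CC)(CC)CC)c(O[Si](C(C)C)(C(C)C)C(C)C)cc1O[Si](C(C)C)(C(C)C)C(C)C | intermediate
18 | 1-[2-{[2,2-dimethyl-7-(triisopropylsilyloxy)-2H-chromen-6-yl]methoxy}-3-(3-methyl-3-triethylsilyloxybutyl)-4,6-bis(triisopropylsilyloxy)phenyl]ethanone | CC(=O)c1c(OCc2cc3C=CC(C)(C)Oc3cc2O[Si](C(C)C)(C(C)C)C(C)C)c(CCC(C)(C)O[Si](CC)(CC)CC)c(O[Si](C(C)C)(C(C)C)C(C)C)cc1O[Si](C(C)C)(C(C)C)C(C)C | intermediate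
19 | 4,4,4-trifluoro-1-[2-{[2,2-dimethyl-7-(triisopropylsilyloxy)-2H-chromen-6-yl]methoxy}-3-(3-methyl-3-triethylsilyloxybutyl)-4,6-bis(triisopropylsilyloxy)phenyl]butane-1,3-dione | O=C(CC(=O)C(F)(F)F)c1c(OCc2cc3C=CC(C)(C)Oc3cc2O[Si](C(C)C)(C(C)C)C(C)C)c(CCC(C)(C)O[Si](CC)(CC)CC)c(O[Si](C(C)C)(C(C)C)C(C)C)cc1O[Si](C(C)C)(C(C)C)C(C)C | intermediate
20 | 2-diazo-1-[2-{[2,2-dimethyl-7-(triisopropylsilyloxy)-2H-chromen-6-yl]methoxy}-3-(3-methyl-3-triethylsilyloxybutyl)-4,6-bis(triisopropylsilyloxy)phenyl]ethanone | [N-]=[N+]=CC(=O)c1c(OCc2cc3C=CC(C)(C)Oc3cc2O[Si](C(C)C)(C(C)C)C(C)C)c(CCC(C)(C)O[Si](CC)(CC)CC)c(O[Si](C(C)C)(C(C)C)C(C)C)cc1O[Si](C(C)C)(C(C)C)C(C)C | intermediate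
21 | (2S)-2-[2,2-dimethyl-7-(triisopropylsilyloxy)-2H-chromen-6-yl]-8-(3-methyl-3-triethylsilyloxybutyl)-5,7-bis(triisopropylsilyloxy)chroman-4-one | CC(C)(O[Si](CC)(CC)CC)CCc1c(O[Si](C(C)C)(C(C)C)C(C)C)cc(O[Si](C(C)C)(C(C)C)C(C)C)c2c1O[C@H](c1cc3c(cc1O[Si](C(C)C)(C(C)C)C(C)C)OC(C)(C)C=C3)CC2=O | intermediate
22 | (2S)-5,7-dihydroxy-2-(7-hydroxy-2,2-dimethyl-2H-chromen-6-yl)-8-(3-hydroxy-3-methylbutyl)chroman-4-one | CC(C)(O)CCc1c(O)cc(O)c2c1O[C@H](c1cc3c(cc1O)OC(C)(C)C=C3)CC2=O | target

**Totals**
Total step count: 13. Longest linear sequence: 9 steps (steps 1–5, then 10–13); the ring-A branch (steps 7–9) and the side-chain branch (step 6) join it at steps 9 and 10.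

**Steps most likely to fail**

Step 12. The carbenoid may be captured by the lone pair of O1 (ylide formation and benzyl migration) faster than it inserts, and a catalyst acting on a terminal diazoketone carbenoid may discriminate poorly between the two enantiotopic benzylic hydrogens. The fallback builds ring C by the chalcone route; it sets out from phenol 17 and aldehyde 9 and returns at 21. Phenol 17 is deprotonated twice with LiN(SiMe3)2 in THF at −78 °C (phenoxide and methyl-ketone enolate) and added to 9 to give the aldol adduct 3-[2,2-dimethyl-7-(TIPSO)-2H-chromen-6-yl]-3-hydroxy-1-[2-hydroxy-3-(3-methyl-3-TESO-butyl)-4,6-bis(TIPSO)phenyl]propan-1-one F1. Dehydration of this electron-rich benzylic alcohol with catalytic pyridinium p-toluenesulfonate in warm toluene should give the 2'-hydroxychalcone (E)-3-[2,2-dimethyl-7-(TIPSO)-2H-chromen-6-yl]-1-[2-hydroxy-3-(3-methyl-3-TESO-butyl)-4,6-bis(TIPSO)phenyl]prop-2-en-1-one F2. Its only free hydroxyl is then added across the enone by asymmetric intramolecular oxa-Michael cyclisation under a bifunctional quinine- or quinidine-derived thiourea (whichever gives the drawn configuration), with chromatography on a chiral stationary phase to bring the 2S enantiomer to purity if the selectivity falls short, giving 21.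

Step 10. Slow proton transfer from the hindered, hydrogen-bonded phenol may let the electron-rich benzylic oxyphosphonium ionise, so that N-alkylation of the hydrazide or C-alkylation competes with ether formation. The fallback sets out from alcohol 10 and returns at 18. Alcohol 10 is converted with MsCl, Et3N and LiCl in THF at 0 °C into the benzylic chloride 6-(chloromethyl)-2,2-dimethyl-7-(TIPSO)-2H-chromene F3, and phenol 17 is O-alkylated with it in a Williamson ether synthesis (K2CO3, catalytic NaI, acetone, 50 °C) to give 18.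

Step 9. Oxidative addition into the iodophenoxide may stall, with protodeiodination taking over. The fallback caps the phenol as its final ether before the coupling; it sets out from iodophenol 15 and alcohol 10 and returns at 18. Mitsunobu etherification of 15 (more acidic than 17) with 10 gives the iodo ether 1-[2-{[2,2-dimethyl-7-(TIPSO)-2H-chromen-6-yl]methoxy}-3-iodo-4,6-bis(TIPSO)phenyl]ethanone F4, and B-alkyl Suzuki coupling of this non-phenolic iodide with alkylborane 16 under the catalyst of step 9 gives 18 directly, bypassing 17.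

**Further compounds**
F1 | step 12 | 3-[2,2-dimethyl-7-(triisopropylsilyloxy)-2H-chromen-6-yl]-3-hydroxy-1-[2-hydroxy-3-(3-methyl-3-triethylsilyloxybutyl)-4,6-bis(triisopropylsilyloxy)phenyl]propan-1-one | O=C(CC(O)c1cc2C=CC(C)(C)Oc2cc1O[Si](C(C)C)(C(C)C)C(C)C)c1c(O)c(CCC(C)(C)O[Si](CC)(CC)CC)c(O[Si](C(C)C)(C(C)C)C(C)C)cc1O[Si](C(C)C)(C(C)C)C(C)C
F2 | step 12 | (E)-3-[2,2-dimethyl-7-(triisopropylsilyloxy)-2H-chromen-6-yl]-1-[2-hydroxy-3-(3-methyl-3-triethylsilyloxybutyl)-4,6-bis(triisopropylsilyloxy)phenyl]prop-2-en-1-one | O=C(/C=C/c1cc2C=CC(C)(C)Oc2cc1O[Si](C(C)C)(C(C)C)C(C)C)c1c(O)c(CCC(C)(C)O[Si](CC)(CC)CC)c(O[Si](C(C)C)(C(C)C)C(C)C)cc1O[Si](C(C)C)(C(C)C)C(C)C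
F3 | step 10 | 6-(chloromethyl)-2,2-dimethyl-7-(triisopropylsilyloxy)-2H-chromene | CC1(C)C=Cc2cc(CCl)c(O[Si](C(C)C)(C(C)C)C(C)C)cc2O1
F4 | step 9 | 1-[2-{[2,2-dimethyl-7-(triisopropylsilyloxy)-2H-chromen-6-yl]methoxy}-3-iodo-4,6-bis(triisopropylsilyloxy)phenyl]ethanone | CC(=O)c1c(OCc2cc3C=CC(C)(C)Oc3cc2O[Si](C(C)C)(C(C)C)C(C)C)c(I)c(O[Si](C(C)C)(C(C)C)C(C)C)cc1O[Si](C(C)C)(C(C)C)C(C)C
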